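**Retrosynthetic overview** (flavonoid numbering: O1, C2, C3, C4, C4a–C8a; ring B primed)

- Ring C (O1–C2–C3–C4–C4a–C8a) is the only ring that is made and it is closed last, at the O1–C2 bond, by an anodic dehydrogenative C–H/O–H coupling of an acyclic (R)-α-hydroxy dihydrochalcone.
- Enabling feature: the free 4'-OH of ring B is para to C2, so two-electron oxidation turns the C2 methylene into the exocyclic carbon of a p-quinone methide. The ring-A phenol oxygen (future O1) is placed for 6-exo-trig addition, and the C3 carbinol steers C2 to 2,3-trans.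
- C6-prenyl and 5-OH: aromatic Claisen rearrangement of a 5-O-(1,1-dimethylallyl) ether after ring closure. Before that, the same ether blocks O5 so that only O1 can cyclize.
- C4–C4a: aryllithium (between the two OMOM groups of a symmetric ring-A arene) plus a Weinreb amide. C2–C1': aryl Grignard plus methyl (R)-glycidate, which supplies C2, C3, C4 and the C3 configuration.
- Ring order: rings A and B are bought as benzene rings; ring C is formed in step 10.

Key step: step 10

Assumption: with C3 fixed, C2 of a 4'-hydroxy dihydroflavonol equilibrates through its ring-opened quinone methide to the 2,3-trans isomer, as is usual for this class.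

**Route**

Step 1
Reactants: 1 4-bromo-2-methoxyphenol
Product: 2 (4-bromo-2-methoxyphenoxy)triisopropylsilane
Conditions: TIPSCl, imidazole, DMF, rt
Reagents that add atoms: triisopropylsilyl chloride, CC(C)[Si](Cl)(C(C)C)C(C)C
Why: Silyl ether protection of the phenol, chosen because the aryl TIPS ether should survive Grignard formation, aryllithium, mild acid and Pd(0) and falls to fluoride just before the key step.

Step 2
Reactants: 2 (4-bromo-2-methoxyphenoxy)triisopropylsilane; 3 methyl (2R)-oxirane-2-carboxylate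
Product: 5 methyl (2R)-2-hydroxy-3-[3-methoxy-4-(triisopropylsilyloxy)phenyl]propanoate, via aryl Grignard reagent 4 (not isolated)
Conditions: Mg, THF, 50 °C; then CuI (10 mol%), 3, THF, −40 to −20 °C; aq NH4Cl
Reagents that add atoms: none
Why: Copper-catalysed SN2 ring opening of the terminal epoxide by an aryl Grignard reagent at the unsubstituted carbon, a standard route from glycidates to 3-aryl lactates, in which the stereocentre of 3 (later C3) is not touched.

Step 3
Reactants: 5 methyl (2R)-2-hydroxy-3-[3-methoxy-4-(triisopropylsilyloxy)phenyl]propanoate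
Product: 6 (2R)-2-hydroxy-N-methoxy-3-[3-methoxy-4-(triisopropylsilyloxy)phenyl]-N-methylpropanamide
Conditions: MeNH(OMe)·HCl, i-PrMgCl, THF, −20 to 0 °C
Reagents that add atoms: N,O-dimethylhydroxylamine hydrochloride, CNOC.Cl
Why: Weinreb amide formation by aminolysis of the ester with the magnesium amide, the hydroxyl being carried as its magnesium alkoxide, which shields the α-stereocentre from enolization.

Step 4
Reactants: 7 5-methoxybenzene-1,3-diol
Product: 8 1-methoxy-3,5-bis(methoxymethoxy)benzene
Conditions: MOMCl, i-Pr2NEt, CH2Cl2, 0 °C to rt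
Reagents that add atoms: chloromethyl methyl ether, COCCl
Why: MOM acetal protection of both phenols, which places the two strongest ortho-directing groups on either side of the carbon that is to be acylated.

Step 5
Reactants: 8 1-methoxy-3,5-bis(methoxymethoxy)benzene (2.5 equiv); 6 (2R)-2-hydroxy-N-methoxy-3-[3-methoxy-4-(triisopropylsilyloxy)phenyl]-N-methylpropanamide
Product: 10 (2R)-2-hydroxy-1-[4-methoxy-2,6-bis(methoxymethoxy)phenyl]-3-[3-methoxy-4-(triisopropylsilyloxy)phenyl]propan-1-one, via aryllithium 9 (not isolated)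
Conditions: n-BuLi, THF, 0 °C; then 6, −78 to 0 °C; aq NH4Cl
Reagents that add atoms: none
Why: Directed ortho-lithiation between the two OMOM groups followed by Weinreb ketone synthesis, in which the first equivalent of 9 deprotonates the hydroxyl and the next adds to give a chelated tetrahedral intermediate that should prevent over-addition and keep the α-stereocentre from enolizing until the quench.

Step 6
Reactants: 10 (2R)-2-hydroxy-1-[4-methoxy-2,6-bis(methoxymethoxy)phenyl]-3-[3-methoxy-4-(triisopropylsilyloxy)phenyl]propan-1-one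
Product: 11 (2R)-1-(2,6-dihydroxy-4-methoxyphenyl)-2-hydroxy-3-[3-methoxy-4-(triisopropylsilyloxy)phenyl]propan-1-one
Conditions: p-TsOH·H2O (0.2 equiv), MeOH, 40 °C
Reagents that add atoms: none
Why: Acid-catalysed transacetalization (MOM cleavage), fast for MOM ethers ortho to a carbonyl, under which the aryl TIPS ether and the α-ketol stereocentre should persist.

Step 7
Reactants: 12 2-methylbut-3-en-2-ol
Product: 13 2-methylbut-3-en-2-yl 2-methylpropyl carbonate
Conditions: n-BuLi, THF, −78 °C; then i-BuOCOCl, −78 °C to rt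
Reagents that add atoms: isobutyl chloroformate, CC(C)COC(=O)Cl
Why: O-acylation of the lithium alkoxide of a tertiary alcohol with a chloroformate (carbonate formation).

Step 8
Reactants: 11 (2R)-1-(2,6-dihydroxy-4-methoxyphenyl)-2-hydroxy-3-[3-methoxy-4-(triisopropylsilyloxy)phenyl]propan-1-one; 13 2-methylbut-3-en-2-yl 2-methylpropyl carbonate (1.1 equiv)
Product: 14 (2R)-2-hydroxy-1-[2-hydroxy-4-methoxy-6-(2-methylbut-3-en-2-yloxy)phenyl]-3-[3-methoxy-4-(triisopropylsilyloxy)phenyl]propan-1-one
Conditions: Pd(PPh3)4 (5 mol%), THF, 0 °C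
Reagents that add atoms: none
Why: Tsuji–Trost O-allylation in which the (1,1-dimethylallyl)palladium cation, formed with loss of CO2 and isobutoxide, is attacked by the phenoxide at its more substituted terminus under kinetic control, a known way to aryl 1,1-dimethylallyl ethers; the two ring-A hydroxyls are equivalent, so only one mono-ether can form, and the remaining hydroxyl stays chelated to the ketone.

Step 9
Reactants: 14 (2R)-2-hydroxy-1-[2-hydroxy-4-methoxy-6-(2-methylbut-3-en-2-yloxy)phenyl]-3-[3-methoxy-4-(triisopropylsilyloxy)phenyl]propan-1-one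
Product: 15 (2R)-2-hydroxy-1-[2-hydroxy-4-methoxy-6-(2-methylbut-3-en-2-yloxy)phenyl]-3-(4-hydroxy-3-methoxyphenyl)propan-1-one
Conditions: TBAF, AcOH, THF, 0 °C
Reagents that add atoms: none
Why: Fluoride-mediated cleavage of the aryl silyl ether, buffered with acetic acid so that the α-ketol is not enolized.

Step 10
Reactants: 15 (2R)-2-hydroxy-1-[2-hydroxy-4-methoxy-6-(2-methylbut-3-en-2-yloxy)phenyl]-3-(4-hydroxy-3-methoxyphenyl)propan-1-one
Product: 17 (2R,3R)-3-hydroxy-2-(4-hydroxy-3-methoxyphenyl)-7-methoxy-5-(2-methylbut-3-en-2-yloxy)-2,3-dihydro-4H-chromen-4-one, via p-quinone methide 16 (not isolated)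
Conditions: RVC anode, Pt cathode, undivided cell, constant current (2 mA cm−2, 2.1 F mol−1), n-Bu4NBF4 (0.1 M), 2,6-lutidine (3 equiv), HFIP (5 equiv), MeCN/CH2Cl2 4:1, rt, argon
Reagents that add atoms: none
Why: Proposed new method: two-electron, two-proton anodic oxidation of the 4-alkyl-2-methoxyphenol of ring B (the most easily oxidized group of 15) should give a phenoxonium ion that loses a C2 proton to 2,6-lutidine and becomes the p-quinone methide 16, and the hydrogen-bonded ring-A phenol oxygen (future O1) then adds to its exocyclic carbon, which re-aromatizes ring B. The closest known reaction type is the oxidative cyclization of 1-(2-hydroxyphenyl)-3-(4-hydroxy- or 4-alkoxyphenyl)propanes to flavans with DDQ through the same quinone methide or benzylic cation, together with anodic benzylic C–H etherification of electron-rich arenes; an α-hydroxy dihydrochalcone has not been cyclized at an anode in this way. Ring C is closed by a 6-exo-trig oxa-1,6-addition (O1 to C2). C2 is the only new stereocentre and is controlled by C3, which comes from 3: in the chair-like transition state the C3 hydroxyl and the quinonoid C2 substituent are both pseudo-equatorial, and since the addition is reversible through 16 a 2,3-cis isomer should drain to the 2,3-trans (2R,3R) product. The step needs oxidation of ring B only (ring A is an acylated, chelated phenol, and the alkene and ketol oxidize at far higher potential), attack by one defined oxygen (O5 is blocked as the 1,1-dimethylallyl ether), no external nucleophile for 16 (MeCN/CH2Cl2 with weakly nucleophilic HFIP as cathodic proton donor), survival of the acid-labile tertiary allyl ether (lutidine buffer) and no over-oxidation to the flavonol (charge limited to about 2.1 F mol−1; the product phenol carries an electron-withdrawing benzylic ether and should oxidize at higher potential).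

Step 11
Reactants: 17 (2R,3R)-3-hydroxy-2-(4-hydroxy-3-methoxyphenyl)-7-methoxy-5-(2-methylbut-3-en-2-yloxy)-2,3-dihydro-4H-chromen-4-one
Product: 19 (2R,3R)-3,5-dihydroxy-2-(4-hydroxy-3-methoxyphenyl)-7-methoxy-6-(3-methylbut-2-en-1-yl)-2,3-dihydro-4H-chromen-4-one, via cyclohexadienone 18 (not isolated)
Conditions: PhMe (degassed), 110 °C, sealed tube, argon
Reagents that add atoms: none
Why: Aromatic Claisen rearrangement ([3,3]-sigmatropic) of the aryl 1,1-dimethylallyl ether to the only free ortho position (C6), then tautomerization of dienone 18, which turns the tertiary allyl group into the 3-methylbut-2-enyl group and frees the 5-OH without involving either stereocentre.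

**Compound list**

1 | 4-bromo-2-methoxyphenol | COc1cc(Br)ccc1O | starting material
2 | (4-bromo-2-methoxyphenoxy)triisopropylsilane | COc1cc(Br)ccc1O[Si](C(C)C)(C(C)C)C(C)C | intermediate
3 | methyl (2R)-oxirane-2-carboxylate (methyl (R)-glycidate) | COC(=O)[C@H]1CO1 | starting material
4 | [3-methoxy-4-(triisopropylsilyloxy)phenyl]magnesium bromide | COc1cc([Mg]Br)ccc1O[Si](C(C)C)(C(C)C)C(C)C | intermediate (not isolated)
5 | methyl (2R)-2-hydroxy-3-[3-methoxy-4-(triisopropylsilyloxy)phenyl]propanoate | COC(=O)[C@H](O)Cc1ccc(O[Si](C(C)C)(C(C)C)C(C)C)c(OC)c1 | intermediate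
6 | (2R)-2-hydroxy-N-methoxy-3-[3-methoxy-4-(triisopropylsilyloxy)phenyl]-N-methylpropanamide | CON(C)C(=O)[C@H](O)Cc1ccc(O[Si](C(C)C)(C(C)C)C(C)C)c(OC)c1 | intermediate
7 | 5-methoxybenzene-1,3-diol | COc1cc(O)cc(O)c1 | starting material
8 | 1-methoxy-3,5-bis(methoxymethoxy)benzene | COCOc1cc(OC)cc(OCOC)c1 | intermediate
9 | [4-methoxy-2,6-bis(methoxymethoxy)phenyl]lithium | COCOc1cc(OC)cc(OCOC)c1[Li] | intermediate (not isolated)
10 | (2R)-2-hydroxy-1-[4-methoxy-2,6-bis(methoxymethoxy)phenyl]-3-[3-methoxy-4-(triisopropylsilyloxy)phenyl]propan-1-one | COCOc1cc(OC)cc(OCOC)c1C(=O)[C@H](O)Cc1ccc(O[Si](C(C)C)(C(C)C)C(C)C)c(OC)c1 | intermediate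
11 | (2R)-1-(2,6-dihydroxy-4-methoxyphenyl)-2-hydroxy-3-[3-methoxy-4-(triisopropylsilyloxy)phenyl]propan-1-one | COc1cc(O)c(C(=O)[C@H](O)Cc2ccc(O[Si](C(C)C)(C(C)C)C(C)C)c(OC)c2)c(O)c1 | intermediate
12 | 2-methylbut-3-en-2-ol | CC(C)(O)C=C | starting material
13 | 2-methylbut-3-en-2-yl 2-methylpropyl carbonate | CC(C)COC(=O)OC(C)(C)C=C | intermediate
14 | (2R)-2-hydroxy-1-[2-hydroxy-4-methoxy-6-(2-methylbut-3-en-2-yloxy)phenyl]-3-[3-methoxy-4-(triisopropylsilyloxy)phenyl]propan-1-one | C=CC(C)(C)Oc1cc(OC)cc(O)c1C(=O)[C@H](O)Cc1ccc(O[Si](C(C)C)(C(C)C)C(C)C)c(OC)c1 | intermediate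
15 | (2R)-2-hydroxy-1-[2-hydroxy-4-methoxy-6-(2-methylbut-3-en-2-yloxy)phenyl]-3-(4-hydroxy-3-methoxyphenyl)propan-1-one | C=CC(C)(C)Oc1cc(OC)cc(O)c1C(=O)[C@H](O)Cc1ccc(O)c(OC)c1 | intermediate
16 | 4-{(2R)-2-hydroxy-3-[2-hydroxy-4-methoxy-6-(2-methylbut-3-en-2-yloxy)phenyl]-3-oxopropylidene}-2-methoxycyclohexa-2,5-dien-1-one (p-quinone methide, alkene geometry not defined) | C=CC(C)(C)Oc1cc(OC)cc(O)c1C(=O)[C@H](O)C=C1C=CC(=O)C(OC)=C1 | intermediate (not isolated)
17 | (2R,3R)-3-hydroxy-2-(4-hydroxy-3-methoxyphenyl)-7-methoxy-5-(2-methylbut-3-en-2-yloxy)-2,3-dihydro-4H-chromen-4-one | COc1cc([C@H]2Oc3cc(OC)cc(OC(C)(C)C=C)c3C(=O)[C@@H]2O)ccc1O | intermediate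
18 | (2R,3R)-3-hydroxy-2-(4-hydroxy-3-methoxyphenyl)-7-methoxy-6-(3-methylbut-2-en-1-yl)-2,3-dihydro-4H-chromene-4,5(6H)-dione (both C6 epimers) | COc1cc([C@H]2OC3=C(C(=O)C(CC=C(C)C)C(OC)=C3)C(=O)[C@@H]2O)ccc1O | intermediate (not isolated)
19 | (2R,3R)-3,5-dihydroxy-2-(4-hydroxy-3-methoxyphenyl)-7-methoxy-6-(3-methylbut-2-en-1-yl)-2,3-dihydro-4H-chromen-4-one | COc1cc([C@H]2Oc3cc(OC)c(CC=C(C)C)c(O)c3C(=O)[C@@H]2O)ccc1O | target

**Step count and risks**

Total step count: 11. Longest linear sequence: 9 steps (1, 2, 3, 5, 6, 8, 9, 10, 11).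

Steps most likely to fail:

1. Step 10 (Proposed new method). Possible failure processes:
   - one-electron phenoxyl radical coupling (dimerization) outrunning the second electron transfer;
   - tautomerization of the quinone methide to the enol of the achiral 1,2-diketone, with loss of the C3 configuration;
   - over-oxidation of the product towards the flavonol;
   - passivation of the anode.

   Fallback, by known chemistry: it sets out from 14, with the silyl ether still in place, and returns at 17. Treatment of 14 with DDQ (1.2 equiv) in dry CH2Cl2 with 4 Å molecular sieves at 0 °C should abstract the benzylic hydride at C2 of the 3-methoxy-4-silyloxybenzyl group. The ring-A phenol then traps the cation, as in the known DDQ cyclization of 1-(2-hydroxyphenyl)-3-arylpropanes to flavans. This should give (2R,3R)-3-hydroxy-7-methoxy-2-[3-methoxy-4-(triisopropylsilyloxy)phenyl]-5-(2-methylbut-3-en-2-yloxy)-2,3-dihydro-4H-chromen-4-one F1. Desilylation with TBAF/AcOH in THF at 0 °C should then give 17, and any 2,3-cis epimer can equilibrate to trans once the 4'-OH is free.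

2. Step 8. Possible failure processes: isomerization of the tertiary ether to the linear prenyl ether through reversible π-allyl formation, double alkylation, and C-allylation of the electron-rich ring.

   Fallback: it sets out from 11 and returns at 14. Copper-catalysed O-propargylation of 11 with 3-chloro-3-methylbut-1-yne (CuCl2·2H2O cat., DBU, MeCN, 0 °C) can only give the tertiary ether. The product would be (2R)-2-hydroxy-1-[2-hydroxy-4-methoxy-6-(2-methylbut-3-yn-2-yloxy)phenyl]-3-[3-methoxy-4-(triisopropylsilyloxy)phenyl]propan-1-one F2. Lindlar semi-hydrogenation (H2, Pd/CaCO3/Pb, quinoline, EtOAc, rt) of F2 should then give 14.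

3. Step 5. Possible failure processes: sluggish addition of the hindered aryllithium to the alkoxide-bearing Weinreb amide, and competing lithiation at the position between OMOM and OMe.

   Fallback: it sets out from 6 and returns at 11, and replaces the acylation by aldehyde addition and oxidation.
   - Silylation of 6 (TESCl, imidazole, CH2Cl2) should give (2R)-N-methoxy-3-[3-methoxy-4-(triisopropylsilyloxy)phenyl]-N-methyl-2-(triethylsilyloxy)propanamide F3.
   - DIBAL-H reduction (THF, −78 °C) should give (2R)-3-[3-methoxy-4-(triisopropylsilyloxy)phenyl]-2-(triethylsilyloxy)propanal F4.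
   - Addition of 9 (THF, −78 °C) should give (2R)-1-[4-methoxy-2,6-bis(methoxymethoxy)phenyl]-3-[3-methoxy-4-(triisopropylsilyloxy)phenyl]-2-(triethylsilyloxy)propan-1-ol F5 as a mixture of carbinol epimers.
   - Dess–Martin oxidation (NaHCO3, CH2Cl2) should give (2R)-1-[4-methoxy-2,6-bis(methoxymethoxy)phenyl]-3-[3-methoxy-4-(triisopropylsilyloxy)phenyl]-2-(triethylsilyloxy)propan-1-one F6.
   - The conditions of step 6 (p-TsOH, MeOH) should then remove the TES group together with both MOM groups and give 11.

**Further compounds**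

F1 | step 10 | (2R,3R)-3-hydroxy-7-methoxy-2-[3-methoxy-4-(triisopropylsilyloxy)phenyl]-5-(2-methylbut-3-en-2-yloxy)-2,3-dihydro-4H-chromen-4-one | COc1cc([C@H]2Oc3cc(OC)cc(OC(C)(C)C=C)c3C(=O)[C@@H]2O)ccc1O[Si](C(C)C)(C(C)C)C(C)C
F2 | step 8 | (2R)-2-hydroxy-1-[2-hydroxy-4-methoxy-6-(2-methylbut-3-yn-2-yloxy)phenyl]-3-[3-methoxy-4-(triisopropylsilyloxy)phenyl]propan-1-one | C#CC(C)(C)Oc1cc(OC)cc(O)c1C(=O)[C@H](O)Cc1ccc(O[Si](C(C)C)(C(C)C)C(C)C)c(OC)c1
F3 | step 5 | (2R)-N-methoxy-3-[3-methoxy-4-(triisopropylsilyloxy)phenyl]-N-methyl-2-(triethylsilyloxy)propanamide | CON(C)C(=O)[C@H](O[Si](CC)(CC)CC)Cc1ccc(O[Si](C(C)C)(C(C)C)C(C)C)c(OC)c1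
F4 | step 5 | (2R)-3-[3-methoxy-4-(triisopropylsilyloxy)phenyl]-2-(triethylsilyloxy)propanal | O=C[C@H](O[Si](CC)(CC)CC)Cc1ccc(O[Si](C(C)C)(C(C)C)C(C)C)c(OC)c1
F5 | step 5 | (2R)-1-[4-methoxy-2,6-bis(methoxymethoxy)phenyl]-3-[3-methoxy-4-(triisopropylsilyloxy)phenyl]-2-(triethylsilyloxy)propan-1-ol (both C1 epimers) | COCOc1cc(OC)cc(OCOC)c1C(O)[C@H](O[Si](CC)(CC)CC)Cc1ccc(O[Si](C(C)C)(C(C)C)C(C)C)c(OC)c1
F6 | step 5 | (2R)-1-[4-methoxy-2,6-bis(methoxymethoxy)phenyl]-3-[3-methoxy-4-(triisopropylsilyloxy)phenyl]-2-(triethylsilyloxy)propan-1-one | COCOc1cc(OC)cc(OCOC)c1C(=O)[C@H](O[Si](CC)(CC)CC)Cc1ccc(O[Si](C(C)C)(C(C)C)C(C)C)c(OC)c1
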